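The data were computed from invented constants; noise was put on by code.

Take the reading at 3.0 min first, and count turnovers before anything else.

the same everywhere: substrate 0.14 M

|  | other conformer | remark | time |
|---|---|---|---|
| north-west | 0.070 M | run made earlier |  |
| flask | 0.0350 M |  | 20 h |

north-west run (percent of the substrate and other conformer together charged)

| time / h | isomer of the product / % | target / % |
|---|---|---|
| 0.500 | 10 | 2 |
| 1.50 | 19 | 13 |
| 3.00 | 22 | 25 |
| 4.00 | 26 | 32 |
| 6.00 | 33 | 39 |

(readings scatter by 1.5 percentage points)

1. share of isomer of the product in isomer of the product plus target at 3.0 min
2. share of isomer of the product in isomer of the product plus target at 1.0 h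
3. share of isomer of the product in isomer of the product plus target at 20 h

In the north-west run, other conformer was 33.3% of the charge and gave 10% isomer of the product by 0.500 h. That is a mean rate of 0.600 /h per unit of that fraction. So 3.0 min is 0.0300 of a turnover, far less than one, and I take both products as still running at their starting rates. Target at 0.500 h, 2%, is thin against a scatter of 1.5 percentage points, so I read its mean rate up to 3.00 h, where 25% gives 0.125 /h per unit of substrate fraction.

Their quotient, 4.80, is the selectivity factor: the rate of isomer of the product over that of target, each per unit of the fraction of its parent. This flask charges 20.0% as other conformer. The early share is the factor times that fraction, over itself plus the substrate fraction, so I estimate 54.5%.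

The forecast gives 93%, 55% and 41%, holding that “the target is still negligible” at 3.0 min; its first value stands above my estimate.

The flask gives 62.9%, 49.2% and 41.7%.

    substrate ⇌ other conformer (K = 0.0993, k = 0.0706 /h)
    substrate → target (k = 0.147 /h)
    other conformer → isomer of the product (k = 1.04 /h)
    target ⇌ isomer of the product (K = 4.58, k = 0.0127 /h)
    other conformer ⇌ dormant form (K = 1.37, k = 0.236 /h)
    2 substrate → homo dimer (k = 0.00132 /M/h)

At 3.0 min the flask stands 8.4 points above my estimate and 30 points below the forecast. With the path from substrate to other conformer struck out, both ways, that share is still 63.2%. A neighbour flask with 0.14 M other conformer charges 50.0% as other conformer, so the factor 4.80 gives 82.8%, and that flask gives 87.0% at 3.0 min.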